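The ten-membered carbocycle (ring A) is disconnected at C3–C4 as an aldol bond (germacrane locants, defined below). A SmI2-mediated intramolecular Reformatsky-type addition of C3, α to the C2 enone carbonyl, onto the C4 methyl ketone closes ring A and creates the tertiary carbinol in one operation. The step exploits the β-hydroxy ketone retron hidden in the C2 acetoxy/C4 hydroxy pair and the 1,3-related C6 oxygen, which lets samarium chelate and set C4. The precursor is an open-chain chloromethyl enone and methyl ketone carried on a 2,3,4-trisubstituted furan, the latent form of the dienyl butenolide (ring B), which is unmasked afterwards by singlet oxygen and dehydration.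

Key step: step 10

Remark on locants: C1(H)=C10(CH3), C2 (OAc), C3 (CH2), C4 (C(OH)CH3), C5 (CH2), C6 (CH–O-methacryloyl), C7=C11 and C8=C9 of the dienyl lactone, C12 lactone carbonyl, C13 hydroxymethyl carbon; in the furan intermediates the furan carries C7, C8, C11 and C12.
Remark on stereochemistry: in ring A the C4 hydroxyl lies anti to both the C2 and the C6 oxygen; the CIP descriptor of C4 changes formally with the substituents (17 and 23) without any change in space.
Assumption: furan-3,4-diyldimethanol, propargyl alcohol and all reagents named under Conditions are taken as commercial.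

Step 1
Reactants: 1 prop-2-yn-1-ol
Product: 3 (2E)-3-iodo-2-methylprop-2-en-1-ol, via alkenylalane 2 (not isolated)
Conditions: AlMe3 (3 equiv), Cp2ZrCl2 (0.25 equiv), CH2Cl2, 0 °C to rt; then I2, THF, −30 to 0 °C
Reagents that add atoms: trimethylaluminium, C[Al](C)C; iodine, II
Why: Zirconocene-catalysed syn-carboalumination of the terminal alkyne (Negishi carboalumination) places methyl on the internal carbon and aluminium on the terminus, and iodinolysis with retention should give the (E)-vinyl iodide.

Step 2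
Reactants: 3 (2E)-3-iodo-2-methylprop-2-en-1-ol
Product: 4 (1E)-3-bromo-1-iodo-2-methylprop-1-ene
Conditions: CBr4, PPh3, CH2Cl2, 0 °C
Reagents that add atoms: carbon tetrabromide, BrC(Br)(Br)Br
Why: The Appel reaction converts the primary allylic alcohol into the bromide under neutral conditions that leave the vinyl iodide and the alkene geometry untouched.

Step 3
Reactants: 5 furan-3,4-diyldimethanol
Product: 6 [4-({[tert-butyl(dimethyl)silyl]oxy}methyl)furan-3-yl]methanol
Conditions: NaH (1.0 equiv), THF, 0 °C; then TBSCl (1.0 equiv), rt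
Reagents that add atoms: tert-butyldimethylsilyl chloride, CC(C)(C)[Si](C)(C)Cl
Why: Monosilylation of the symmetrical diol through its sparingly soluble monosodium alkoxide (O-silylation of an alkoxide) should favour the mono-TBS ether because the monoalkoxide is silylated as it forms.

Step 4
Reactants: 6 [4-({[tert-butyl(dimethyl)silyl]oxy}methyl)furan-3-yl]methanol
Product: 7 4-({[tert-butyl(dimethyl)silyl]oxy}methyl)furan-3-carbaldehyde
Conditions: MnO2, CH2Cl2, rt
Reagents that add atoms: none
Why: MnO2 oxidation of benzylic-type alcohols should take the furylmethanol to the aldehyde without touching the furan or the silyl ether.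

Step 5
Reactants: 7 4-({[tert-butyl(dimethyl)silyl]oxy}methyl)furan-3-carbaldehyde; 4 (1E)-3-bromo-1-iodo-2-methylprop-1-ene
Product: 10 4-(TBSO-methyl)-2-[(2E)-3-iodo-2-methylprop-2-en-1-yl]furan-3-carbaldehyde, via lithium amino alkoxide 8 (not isolated), via C8-lithiated amino alkoxide 9 (not isolated)
Conditions: LiN(Me)CH2CH2NMe2 (from Me2NCH2CH2NHMe and n-BuLi), THF, −78 °C; n-BuLi, −78 to −20 °C; 4, −78 °C to rt; H2O
Reagents that add atoms: none
Why: Addition of the lithium amide to the aldehyde gives an α-amino alkoxide that masks the carbonyl and directs ortho-lithiation to the adjacent furan α-carbon (C8), and SN2 alkylation of the furyllithium by the allylic bromide followed by hydrolytic release of the aldehyde should give the 2,3,4-trisubstituted furan (directed ortho-metalation and alkylation).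

Step 6
Reactants: 10 4-(TBSO-methyl)-2-[(2E)-3-iodo-2-methylprop-2-en-1-yl]furan-3-carbaldehyde
Product: 11 (1R)-1-{4-(TBSO-methyl)-2-[(2E)-3-iodo-2-methylprop-2-en-1-yl]furan-3-yl}but-3-en-1-ol
Conditions: (+)-Ipc2B(allyl) [from (+)-Ipc2BOMe and allylMgBr], Et2O, −78 °C; then NaOH, H2O2
Reagents that add atoms: (+)-B-allyldiisopinocampheylborane, C=CCB([C@H]1C[C@H]2C[C@@H]([C@@H]1C)C2(C)C)[C@H]1C[C@H]2C[C@@H]([C@@H]1C)C2(C)C, made in the flask from allylmagnesium bromide, C=CC[Mg]Br
Why: Brown allylation through a closed chair transition state with the aldehyde substituent equatorial sets C6, and the (+)-Ipc2B(allyl) antipode, the one that converts aryl aldehydes into (R)-carbinols, should give the (R)-alcohol whose allyl group is a masked acetonyl unit.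

Step 7
Reactants: 11 (1R)-1-{4-(TBSO-methyl)-2-[(2E)-3-iodo-2-methylprop-2-en-1-yl]furan-3-yl}but-3-en-1-ol
Product: 12 PMB ether of 11 (C6–OPMB, 6R)
Conditions: NaH, PMBCl, Bu4NI (cat.), THF/DMF, 0 °C to rt
Reagents that add atoms: 4-methoxybenzyl chloride, COc1ccc(CCl)cc1
Why: Williamson etherification of the sodium alkoxide installs a chelating, oxidatively removable ether that is a poor leaving group and so resists β-elimination once C4 becomes a ketone.

Step 8
Reactants: 12 PMB ether (vinyl iodide)
Product: 14 (3E)-1-chloro-4-methyl-5-{3-[(1R)-1-(PMB-oxy)but-3-en-1-yl]-4-(TBSO-methyl)furan-2-yl}pent-3-en-2-one, via vinyllithium 13 (not isolated)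
Conditions: t-BuLi (2.1 equiv), Et2O, −78 °C; then ClCH2C(O)N(OMe)Me, −78 to 0 °C; aq NH4Cl
Reagents that add atoms: 2-chloro-N-methoxy-N-methylacetamide, CON(C)C(=O)CCl
Why: Iodine–lithium exchange proceeds with retention of the (E)-geometry and the vinyllithium adds once to the N-methoxy-N-methylamide (Weinreb ketone synthesis), the chelated tetrahedral intermediate collapsing to the chloromethyl enone only on work-up.

Step 9
Reactants: 14 chloromethyl enone with terminal alkene
Product: 15 (3E)-1-chloro-4-methyl-5-{3-[(1R)-1-(PMB-oxy)-3-oxobutyl]-4-(TBSO-methyl)furan-2-yl}pent-3-en-2-one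
Conditions: PdCl2 (10 mol %), CuCl, O2 (1 atm), DMF/H2O (7:1), rt
Reagents that add atoms: water, O
Why: Tsuji–Wacker oxidation of the monosubstituted terminal alkene should give the methyl ketone with Markovnikov selectivity, the trisubstituted enone alkene and the furan being far less reactive toward divalent palladium.

Step 10
Reactants: 15 chloromethyl enone/methyl ketone
Product: 17 ten-membered β-hydroxy enone (C2 ketone; C4 tertiary alcohol; C6–OPMB; 4R,6R), via samarium dienolate 16 (not isolated)
Conditions: SmI2 (2.5 equiv), THF, −78 °C, slow addition of 15 (final ca. 2 mM); aq NH4Cl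
Reagents that add atoms: none
Why: Two equivalents of SmI2 reduce the C3–Cl bond of the α'-chloro enone to the trivalent samarium dienolate 16, which can be nucleophilic only at C3, and this carbon adds to the C4 methyl ketone. The closest known reaction type is the SmI2-promoted intramolecular Reformatsky (aldol) cyclisation of α-halo carbonyl compounds, which is known to close medium rings. Ring A is closed in a 10-(enolendo)-exo-trig mode, helped by the E-alkene and the furan edge, which already hold four ring atoms in a turn. The new stereocentre C4 is controlled by the C6 stereocentre: the oxophilic metal is held by the enolate oxygen, the ketone oxygen and the C6 ether oxygen, and C3 attacks the chelated ketone from the face anti to C7, which places the C4 hydroxyl anti to the C6 oxygen. The step needs regioselective enolate formation (secured by the position of the chlorine), chemoselective reduction of C–Cl before ketone or enone (secured by the much faster reduction of α-halo ketones) and cyclisation over oligomerisation (secured by slow addition at high dilution).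

Step 11
Reactants: 17 ten-membered β-hydroxy enone
Product: 18 anti-diol (C2–OH, C4–OH; C6–OPMB; 2S,4S,6R)
Conditions: Me4NBH(OAc)3, MeCN/AcOH (1:1), −30 °C
Reagents that add atoms: none
Why: In the Evans–Saksena reduction the C4 hydroxyl binds boron and delivers hydride intramolecularly to the C2 carbonyl through a chair-like six-membered transition state, which should give 1,2-reduction of the enone to the 1,3-anti diol with the C2 hydroxyl on the face opposite to the C4 hydroxyl.

Step 12
Reactants: 18 anti-diol (furan)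
Product: 20 C8 lactol (γ-hydroxybutenolide; C8 epimers), via furan endoperoxide 19 (not isolated)
Conditions: O2, tetraphenylporphyrin (cat.), visible light, iPr2NEt, CH2Cl2, −78 °C
Reagents that add atoms: dioxygen, O=O
Why: [4+2] cycloaddition of singlet oxygen to the electron-rich furan is much faster than the ene reaction at the trisubstituted alkene, and base-induced Kornblum–DeLaMare fragmentation of the endoperoxide, whose only bridgehead hydrogen sits on C12, should give the C12 carbonyl and the C8 lactol regioselectively.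

Step 13
Reactants: 20 C8 lactol
Product: 22 dienyl enol lactone (C2–OAc; C4–OH; C6–OPMB; C13–OTBS; 2S,4S,6R), via C2/C8 diacetate 21 (not isolated)
Conditions: Ac2O, Et3N, DMAP (cat.), CH2Cl2, 0 °C to rt
Reagents that add atoms: acetic anhydride, CC(=O)OC(C)=O
Why: DMAP-catalysed acetylation esterifies the secondary allylic C2 hydroxyl and the lactol hydroxyl but not the hindered tertiary C4 hydroxyl, and amine-promoted β-elimination of acetic acid across C8–C9 should give the enol lactone, whose C8=C9 geometry is dictated by ring A.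

Step 14
Reactants: 22 dienyl enol lactone (C6–OPMB)
Product: 23 C6 alcohol (C2–OAc; C4–OH; C13–OTBS; 2S,4R,6R)
Conditions: DDQ, CH2Cl2/pH 7 phosphate buffer, 0 °C
Reagents that add atoms: none
Why: Oxidative PMB cleavage by DDQ proceeds by hydride abstraction from the electron-rich benzylic position and hydrolysis of the oxocarbenium ion, and should leave the acetate, the silyl ether and the electron-poor trienyl lactone intact.

Step 15
Reactants: 23 C6 alcohol
Product: 24 C6 methacrylate (C13–OTBS; 2S,4S,6R)
Conditions: methacrylic anhydride, Et3N, DMAP (cat.), CH2Cl2, 0 °C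
Reagents that add atoms: methacrylic anhydride, C=C(C)C(=O)OC(=O)C(C)=C
Why: DMAP-catalysed acyl transfer (Steglich-type esterification) acylates the secondary C6 hydroxyl, the tertiary C4 hydroxyl being too hindered to react at 0 °C.

Step 16
Reactants: 24 C6 methacrylate (C13–OTBS)
Product: 25 target CNP0246543.2
Conditions: HF·pyridine, pyridine, THF, 0 °C
Reagents that add atoms: none
Why: Fluoride-mediated desilylation with buffered HF·pyridine removes the primary TBS ether and should not cleave the acetate, the methacrylate or the enol lactone.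

Compound list
1 | prop-2-yn-1-ol (propargyl alcohol) | C#CCO | starting material
2 | dimethyl[(1E)-3-(dimethylalumanyloxy)-2-methylprop-1-en-1-yl]alumane (alkenylalane) | C[Al](C)OC/C(C)=C/[Al](C)C | intermediate
3 | (2E)-3-iodo-2-methylprop-2-en-1-ol | OC/C(C)=C/I | intermediate
4 | (1E)-3-bromo-1-iodo-2-methylprop-1-ene | BrC/C(C)=C/I | intermediate
5 | furan-3,4-diyldimethanol | OCc1cocc1CO | starting material
6 | [4-({[tert-butyl(dimethyl)silyl]oxy}methyl)furan-3-yl]methanol | CC(C)(C)[Si](C)(C)OCc1cocc1CO | intermediate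
7 | 4-({[tert-butyl(dimethyl)silyl]oxy}methyl)furan-3-carbaldehyde | CC(C)(C)[Si](C)(C)OCc1cocc1C=O | intermediate
8 | lithium α-amino alkoxide from 7 and LiN(Me)CH2CH2NMe2 | CC(C)(C)[Si](C)(C)OCc1cocc1C(O[Li])N(C)CCN(C)C | intermediate
9 | alkoxide 8 lithiated at the furan α-carbon next to the masked formyl group (C8) | CC(C)(C)[Si](C)(C)OCc1coc([Li])c1C(O[Li])N(C)CCN(C)C | intermediate
10 | 4-(TBSO-methyl)-2-[(2E)-3-iodo-2-methylprop-2-en-1-yl]furan-3-carbaldehyde | CC(C)(C)[Si](C)(C)OCc1coc(C/C(C)=C/I)c1C=O | intermediate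
11 | (1R)-1-{4-(TBSO-methyl)-2-[(2E)-3-iodo-2-methylprop-2-en-1-yl]furan-3-yl}but-3-en-1-ol | CC(C)(C)[Si](C)(C)OCc1coc(C/C(C)=C/I)c1[C@H](O)CC=C | intermediate
12 | 4-methoxybenzyl ether of 11 (6R) | CC(C)(C)[Si](C)(C)OCc1coc(C/C(C)=C/I)c1[C@H](OCc1ccc(OC)cc1)CC=C | intermediate
13 | (E)-vinyllithium from 12 (Li in place of I) | CC(C)(C)[Si](C)(C)OCc1coc(C/C(C)=C/[Li])c1[C@H](OCc1ccc(OC)cc1)CC=C | intermediate
14 | (3E)-1-chloro-4-methyl-5-{3-[(1R)-1-(4-methoxybenzyloxy)but-3-en-1-yl]-4-(TBSO-methyl)furan-2-yl}pent-3-en-2-one | CC(C)(C)[Si](C)(C)OCc1coc(C/C(C)=C/C(=O)CCl)c1[C@H](OCc1ccc(OC)cc1)CC=C | intermediate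
15 | (3E)-1-chloro-4-methyl-5-{3-[(1R)-1-(4-methoxybenzyloxy)-3-oxobutyl]-4-(TBSO-methyl)furan-2-yl}pent-3-en-2-one | CC(C)(C)[Si](C)(C)OCc1coc(C/C(C)=C/C(=O)CCl)c1[C@H](OCc1ccc(OC)cc1)CC(C)=O | intermediate
16 | trivalent samarium dienolate of 15 (O–SmI2 on C2, C2=C3 methylene) | CC(C)(C)[Si](C)(C)OCc1coc(C/C(C)=C/C(=C)O[Sm](I)I)c1[C@H](OCc1ccc(OC)cc1)CC(C)=O | intermediate
17 | furan-fused ten-membered β-hydroxy enone: C2 ketone, (1(10)E)-alkene, C4 hydroxy and methyl, C6 OPMB, C13 OTBS; (4R,6R), C4–OH anti to C6–O | COc1ccc(CO[C@@H]2C[C@@](C)(O)CC(=O)/C=C(C)/Cc3occ(CO[Si](C)(C)C(C)(C)C)c32)cc1 | intermediate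
18 | furan-fused ten-membered diol: C2 and C4 hydroxy (anti), C6 OPMB, C13 OTBS; (2S,4S,6R) | COc1ccc(CO[C@@H]2C[C@@](C)(O)C[C@H](O)/C=C(C)/Cc3occ(CO[Si](C)(C)C(C)(C)C)c32)cc1 | intermediate
19 | furan endoperoxide of 18 (O–O bridge between C8 and C12; mixture at C8/C12) | COc1ccc(CO[C@@H]2C[C@@](C)(O)C[C@H](O)/C=C(C)/CC34OOC(O3)C(CO[Si](C)(C)C(C)(C)C)=C42)cc1 | intermediate
20 | 8-hydroxy-7(11)-en-12,8-olide (C8 lactol, C8 epimers) with C2 and C4 hydroxy, C6 OPMB, C13 OTBS; (2S,4S,6R) | COc1ccc(CO[C@@H]2C[C@@](C)(O)C[C@H](O)/C=C(C)/CC3(O)OC(=O)C(CO[Si](C)(C)C(C)(C)C)=C32)cc1 | intermediate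
21 | C2/C8 diacetate of 20 (C8 epimers) | COc1ccc(CO[C@@H]2C[C@@](C)(O)C[C@H](OC(C)=O)/C=C(C)/CC3(OC(C)=O)OC(=O)C(CO[Si](C)(C)C(C)(C)C)=C32)cc1 | intermediate
22 | 1(10)E,7(11),8-trien-12,8-olide with C2 OAc, C4 OH, C6 OPMB, C13 OTBS; (2S,4S,6R) | COc1ccc(CO[C@@H]2C[C@@](C)(O)C[C@H](OC(C)=O)/C=C(C)/C=C3/OC(=O)C(CO[Si](C)(C)C(C)(C)C)=C32)cc1 | intermediate
23 | 1(10)E,7(11),8-trien-12,8-olide with C2 OAc, C4 OH, C6 OH, C13 OTBS; (2S,4R,6R) | O[C@@H]1C[C@@](C)(O)C[C@H](OC(C)=O)/C=C(C)/C=C2/OC(=O)C(CO[Si](C)(C)C(C)(C)C)=C21 | intermediate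
24 | C6 methacrylate of 23 (C13 OTBS); (2S,4S,6R) | C=C(C)C(=O)O[C@@H]1C[C@@](C)(O)C[C@H](OC(C)=O)/C=C(C)/C=C2/OC(=O)C(CO[Si](C)(C)C(C)(C)C)=C21 | intermediate
25 | CNP0246543.2: (2S,4S,6R)-2-acetoxy-4,13-dihydroxy-6-(methacryloyloxy)germacra-1(10)E,7(11),8-trien-12,8-olide | C=C(C)C(=O)O[C@@H]1C[C@@](C)(O)C[C@H](OC(C)=O)/C=C(C)/C=C2/OC(=O)C(CO)=C21 | target

Total step count: 16. Longest linear sequence: 14 steps (5 to 25, steps 3–16); steps 1–2 make the allylic bromide 4 that joins in step 5.

Steps most likely to fail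

Step 10 (ring closure). The samarium enolate may be protonated before it cyclises (net dechlorination), may add to a second molecule (oligomers), or may attack the wrong face of the C4 ketone if the three-point chelate does not form. Fallback, from 15 back to 17: reductive silylation of the chloromethyl ketone (Zn dust, Me3SiCl, Et2O, 0 °C) gives regiospecifically the 2-(trimethylsilyloxy)diene F1, and a chelation-controlled intramolecular Mukaiyama aldol addition (Me2AlCl, CH2Cl2, −78 °C, high dilution, aqueous work-up) closes the same C3–C4 bond through an open transition state with the aluminium held between the C4 carbonyl and the C6 ether oxygen.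

Step 13 (acetylation and dehydration of the lactol). The C8 acyloxocarbenium ion may be captured across the ring by the free C4 hydroxyl (transannular ketal formation) faster than the C9 proton is lost, or the tertiary alcohol may be acetylated on prolonged exposure. Fallback, from 18 back to 25: the C2 hydroxyl is acetylated first (Ac2O, pyridine, DMAP cat., 0 °C) to give the C2 monoacetate F2, and the tertiary hydroxyl is capped (TESOTf, 2,6-lutidine, CH2Cl2, −78 °C) as the C4 triethylsilyl ether F3. Photooxygenation as in step 12 then leads through the endoperoxide F4 to the C8 lactol F5. Ac2O/Et3N/DMAP gives the lactol acetate F6, which can now only eliminate to the dienyl enol lactone F7. DDQ frees the C6 alcohol F8, methacrylic anhydride/Et3N/DMAP gives the methacrylate F9, and HF·pyridine removes both silyl groups to give 25.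

Step 5 (directed lithiation and alkylation). Lithiation may compete at the other furan α-carbon (C12, next to the silyloxymethyl group) and be followed by silyl migration from oxygen to carbon, and excess alkyllithium may undergo halogen–metal exchange with the vinyl iodide. Fallback, from 6 back to 10: at the alcohol oxidation level the lithium alkoxide itself directs the metalation (n-BuLi, 2.2 equiv, THF, −78 to 0 °C) to give the C8-lithiated alkoxide F10, alkylation with 4 gives the 2-allylated furylmethanol F11, and MnO2 oxidation then gives 10.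

Further compounds
F1 | step 10 | (3E)-2-(trimethylsilyloxy)diene from 15 (Me3SiO on C2, C2=C3 methylene, C4 methyl ketone retained) | CC(C)(C)[Si](C)(C)OCc1coc(C/C(C)=C/C(=C)O[Si](C)(C)C)c1[C@H](OCc1ccc(OC)cc1)CC(C)=O
F2 | step 13 | C2 monoacetate of 18 (furan; C4 OH; C6 OPMB; C13 OTBS) | COc1ccc(CO[C@@H]2C[C@@](C)(O)C[C@H](OC(C)=O)/C=C(C)/Cc3occ(CO[Si](C)(C)C(C)(C)C)c32)cc1
F3 | step 13 | C4 triethylsilyl ether of F2 | COc1ccc(CO[C@@H]2C[C@@](C)(O[Si](CC)(CC)CC)C[C@H](OC(C)=O)/C=C(C)/Cc3occ(CO[Si](C)(C)C(C)(C)C)c32)cc1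
F4 | step 13 | furan endoperoxide of F3 | COc1ccc(CO[C@@H]2C[C@@](C)(O[Si](CC)(CC)CC)C[C@H](OC(C)=O)/C=C(C)/CC34OOC(O3)C(CO[Si](C)(C)C(C)(C)C)=C42)cc1
F5 | step 13 | C8 lactol with C2 OAc and C4 OTES (C8 epimers) | COc1ccc(CO[C@@H]2C[C@@](C)(O[Si](CC)(CC)CC)C[C@H](OC(C)=O)/C=C(C)/CC3(O)OC(=O)C(CO[Si](C)(C)C(C)(C)C)=C32)cc1
F6 | step 13 | C8 acetate of lactol F5 | COc1ccc(CO[C@@H]2C[C@@](C)(O[Si](CC)(CC)CC)C[C@H](OC(C)=O)/C=C(C)/CC3(OC(C)=O)OC(=O)C(CO[Si](C)(C)C(C)(C)C)=C32)cc1
F7 | step 13 | dienyl enol lactone with C2 OAc, C4 OTES, C6 OPMB, C13 OTBS | COc1ccc(CO[C@@H]2C[C@@](C)(O[Si](CC)(CC)CC)C[C@H](OC(C)=O)/C=C(C)/C=C3/OC(=O)C(CO[Si](C)(C)C(C)(C)C)=C32)cc1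
F8 | step 13 | C6 alcohol from F7 (C4 OTES, C13 OTBS) | O[C@@H]1C[C@@](C)(O[Si](CC)(CC)CC)C[C@H](OC(C)=O)/C=C(C)/C=C2/OC(=O)C(CO[Si](C)(C)C(C)(C)C)=C21
F9 | step 13 | C6 methacrylate of F8 (C4 OTES, C13 OTBS) | C=C(C)C(=O)O[C@@H]1C[C@@](C)(O[Si](CC)(CC)CC)C[C@H](OC(C)=O)/C=C(C)/C=C2/OC(=O)C(CO[Si](C)(C)C(C)(C)C)=C21
F10 | step 5 | dilithio species from 6 (lithium alkoxide, lithium on the adjacent furan α-carbon) | CC(C)(C)[Si](C)(C)OCc1coc([Li])c1CO[Li]
F11 | step 5 | {4-(TBSO-methyl)-2-[(2E)-3-iodo-2-methylprop-2-en-1-yl]furan-3-yl}methanol | CC(C)(C)[Si](C)(C)OCc1coc(C/C(C)=C/I)c1CO
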